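A direct plan would fold the dimethoxylated 3,5,7-triketo ester A1, built from methyl methoxyacetate by polyanion acylations, into the acylphloroglucinol A2 by Claisen cyclization, would C-aroylate A2 and cyclodehydrate it to the 5,7-dihydroxyflavone A3, and would finish by 7-O-methylation and hydrogenolysis. Its weakest steps would be:
- the folding of A1, an unstorable polyketone with methoxyls on two chain carbons, which could as well close by aldol or to pyrones;
- the aroylation of A2, which would have to occur once and at carbon in a polyanion with three free phenols;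
- the methylation of A3, which would have to tell the 7-hydroxyl from the 5-hydroxyl and stop there.

The route closes ring A last, on a finished ring C. Flavone carbons C5–C8, with their four contiguous oxygens, are the four carbons of dimethyl squarate; C4a and C8a are the C5=C6 alkene of a 2-aryl-3-alkoxy-4-pyranone. The pyranone, metalated at C6, is added to squarate (C8–C8a bond) and the carbinol oxygen is methylated. Heating then opens the cyclobutenone to a dienylketene, whose 6π electrocyclization and enolization form the C4a–C5 bond and the arene. The ketene carbonyl emerges as the free 5-hydroxyl and the methylated carbinol as the 8-methoxyl, so the route needs no polyketide folding, no polyanion aroylation and no choice between phenols.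

Key step: step 6

Remark: pyromeconic acid, 3,4-bis(benzyloxy)phenylboronic acid, dimethyl squarate and the zinc amide base (THF solution) are taken as purchased; PMB = 4-methoxybenzyl, TMP = 2,2,6,6-tetramethylpiperidide.

Step 1
Reactants: 1 3-hydroxy-4H-pyran-4-one (pyromeconic acid)
Product: 2 2-bromo-3-hydroxy-4H-pyran-4-one
Conditions: NBS (1.0 equiv), MeCN, 0 °C to rt
Reagents that add atoms: N-bromosuccinimide, O=C1CCC(=O)N1Br
Why: Electrophilic halogenation of an enol: in 3-hydroxy-4-pyranones the hydroxyl activates its ortho carbon C2, the site of their halogenation and hydroxymethylation, while C5 and C6 lack this activation.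

Step 2
Reactants: 2 2-bromo-3-hydroxy-4H-pyran-4-one
Product: 3 2-bromo-3-[(4-methoxybenzyl)oxy]-4H-pyran-4-one
Conditions: PMBCl (1.2 equiv), K2CO3 (1.5 equiv), DMF, 50 °C
Reagents that add atoms: 4-methoxybenzyl chloride, COc1ccc(CCl)cc1
Why: Williamson etherification of the acidic enolic hydroxyl, as in the O-benzylation of maltol; the ether removes the only acidic proton before the organometallic steps and can later be hydrogenolysed together with the benzyl ethers.

Step 3
Reactants: 3 2-bromo-3-[(4-methoxybenzyl)oxy]-4H-pyran-4-one; 4 3,4-bis(benzyloxy)phenylboronic acid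
Product: 5 2-[3,4-bis(benzyloxy)phenyl]-3-[(4-methoxybenzyl)oxy]-4H-pyran-4-one
Conditions: Pd(PPh3)4 (5 mol %), K3PO4 (2 equiv), 1,4-dioxane–H2O (10:1), 80 °C
Reagents that add atoms: none
Why: Suzuki–Miyaura coupling: the C2–Br bond of a vinylogous acyl bromide should add readily to zerovalent palladium, and the weak phosphate base should spare the pyranone from conjugate ring opening.

Step 4
Reactants: 5 2-[3,4-bis(benzyloxy)phenyl]-3-[(4-methoxybenzyl)oxy]-4H-pyran-4-one
Product: 7 2-[3,4-bis(benzyloxy)phenyl]-6-iodo-3-[(4-methoxybenzyl)oxy]-4H-pyran-4-one, via bis(pyranyl)zinc 6 (not isolated)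
Conditions: (TMP)2Zn·2MgCl2·2LiCl (0.6 equiv), THF, −30 °C to rt; I2 (1.3 equiv), 0 °C; aq. Na2S2O3
Reagents that add atoms: iodine, [I][I]
Why: Directed C–H zincation followed by iodinolysis: the MgCl2 of the base binds the C4 carbonyl oxygen and acidifies the only C–H next to the ring oxygen, C6, the position at which benzo-fused 4-pyranones (chromones, at C2) are expected to be zincated by this reagent, and the covalent C–Zn bond tolerates the pyranone carbonyl and the benzylic ethers.

Step 5
Reactants: 7 2-[3,4-bis(benzyloxy)phenyl]-6-iodo-3-[(4-methoxybenzyl)oxy]-4H-pyran-4-one; 8 dimethyl squarate (3,4-dimethoxycyclobut-3-ene-1,2-dione)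
Product: 11 4-{6-[3,4-bis(benzyloxy)phenyl]-5-[(4-methoxybenzyl)oxy]-4-oxo-4H-pyran-2-yl}-2,3,4-trimethoxycyclobut-2-en-1-one (racemic), via pyranylmagnesium chloride 9 (not isolated), via chloromagnesium alkoxide 10 (not isolated)
Conditions: iPrMgCl·LiCl (1.1 equiv), THF, −78 °C; 8 (1.5 equiv), −78 to −40 °C; MeOTf (2 equiv), −78 to 0 °C; aq. NaHCO3
Reagents that add atoms: methyl trifluoromethanesulfonate, COS(=O)(=O)C(F)(F)F
Why: Iodine–magnesium exchange, 1,2-addition to a squarate carbonyl and O-alkylation: exchange at the activated sp2 C–I bond should outrun attack on the poorly electrophilic vinylogous ester at −78 °C, the alkenylmagnesium should add to one of the two equivalent carbonyl groups of 8, and MeOTf should cap the tertiary alkoxide as its methyl ether; the new quaternary stereocentre forms as a racemate and is destroyed in step 6.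

Step 6
Reactants: 11 4-{6-[3,4-bis(benzyloxy)phenyl]-5-[(4-methoxybenzyl)oxy]-4-oxo-4H-pyran-2-yl}-2,3,4-trimethoxycyclobut-2-en-1-one
Product: 14 2-[3,4-bis(benzyloxy)phenyl]-5-hydroxy-6,7,8-trimethoxy-3-[(4-methoxybenzyl)oxy]-4H-chromen-4-one, via dienylketene 12 (not isolated), via 4aH-dienone 13 (not isolated)
Conditions: degassed PhMe (0.01 M), argon, 110 °C
Reagents that add atoms: none
Why: On heating, the cyclobutenone should undergo conrotatory 4π electrocyclic opening of its C1–C4 bond, with the C4 methoxyl turning outward and the pyranyl group inward, to give the (Z)-dienylketene 12; a thermal disrotatory 6π electrocyclization across the ketene C=C, the dimethoxy alkene and the pyranone C5=C6 bond then joins the ketene carbon to pyranone C5 (the C4a–C5 bond of the flavone), and dienone 13 enolizes at its doubly activated C4a–H to the phenol. The closest known reaction is the Moore rearrangement of 4-alkenyl- and 4-heteroaryl-4-alkoxycyclobutenones to 4-alkoxyphenols. Ring A is the only ring closed, as a six-membered carbocycle by 6π electrocyclization with the pyranone alkene as the terminal 2π unit, and ring C is carried through intact. No stereocentre remains: the quaternary centre of 11 is lost on ring opening and the C4a centre of 13 on enolization. The step needs inward rotation of the pyranyl group, which the outward preference of the donor methoxyl secures, and C–C closure in preference to other ketene capture, which is secured because only closure at the nucleophilic alpha-carbon of the vinylogous ester leads on to an arene (attack on the ring oxygen would give a zwitterion that reverts), because the carbinol is a methyl ether that cannot lactonize to a butenolide, and because no free hydroxyl is present until the product forms at high dilution. The oxygen pattern is fixed by connectivity: the ketene carbonyl becomes the 5-hydroxyl, hydrogen-bonded to the C4 carbonyl, and the methylated carbinol becomes the 8-methoxyl.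

Step 7
Reactants: 14 2-[3,4-bis(benzyloxy)phenyl]-5-hydroxy-6,7,8-trimethoxy-3-[(4-methoxybenzyl)oxy]-4H-chromen-4-one
Product: 15 3,5,3',4'-tetrahydroxy-6,7,8-trimethoxyflavone
Conditions: H2 (1 atm), Pd(OH)2/C (20%), THF–MeOH, rt
Reagents that add atoms: none
Why: Palladium-catalysed hydrogenolysis of the two benzyl ethers and the 4-methoxybenzyl ether; the aryl methyl ethers, the chelated 5-hydroxyl and the chromone C2=C3 bond should be inert under one atmosphere of H2 at rt.

**Compound list**

1 | 3-hydroxy-4H-pyran-4-one (pyromeconic acid) | O=c1ccocc1O | starting material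
2 | 2-bromo-3-hydroxy-4H-pyran-4-one | O=c1ccoc(Br)c1O | intermediate
3 | 2-bromo-3-[(4-methoxybenzyl)oxy]-4H-pyran-4-one | O=c1ccoc(Br)c1OCc1ccc(OC)cc1 | intermediate
4 | 3,4-bis(benzyloxy)phenylboronic acid | OB(O)c1ccc(OCc2ccccc2)c(OCc2ccccc2)c1 | starting material
5 | 2-[3,4-bis(benzyloxy)phenyl]-3-[(4-methoxybenzyl)oxy]-4H-pyran-4-one | O=c1ccoc(-c2ccc(OCc3ccccc3)c(OCc3ccccc3)c2)c1OCc1ccc(OC)cc1 | intermediate
6 | bis{6-[3,4-bis(benzyloxy)phenyl]-5-[(4-methoxybenzyl)oxy]-4-oxo-4H-pyran-2-yl}zinc | [Zn](c1cc(=O)c(OCc2ccc(OC)cc2)c(-c2ccc(OCc3ccccc3)c(OCc3ccccc3)c2)o1)c1cc(=O)c(OCc2ccc(OC)cc2)c(-c2ccc(OCc3ccccc3)c(OCc3ccccc3)c2)o1 | intermediate (not isolated)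
7 | 2-[3,4-bis(benzyloxy)phenyl]-6-iodo-3-[(4-methoxybenzyl)oxy]-4H-pyran-4-one | Ic1cc(=O)c(OCc2ccc(OC)cc2)c(-c2ccc(OCc3ccccc3)c(OCc3ccccc3)c2)o1 | intermediate
8 | dimethyl squarate (3,4-dimethoxycyclobut-3-ene-1,2-dione) | COC1=C(OC)C(=O)C1=O | starting material
9 | {6-[3,4-bis(benzyloxy)phenyl]-5-[(4-methoxybenzyl)oxy]-4-oxo-4H-pyran-2-yl}magnesium chloride | Cl[Mg]c1cc(=O)c(OCc2ccc(OC)cc2)c(-c2ccc(OCc3ccccc3)c(OCc3ccccc3)c2)o1 | intermediate (not isolated)
10 | chloromagnesium 1-{6-[3,4-bis(benzyloxy)phenyl]-5-[(4-methoxybenzyl)oxy]-4-oxo-4H-pyran-2-yl}-2,3-dimethoxy-4-oxocyclobut-2-en-1-olate (racemic) | Cl[Mg]OC1(c2cc(=O)c(OCc3ccc(OC)cc3)c(-c3ccc(OCc4ccccc4)c(OCc4ccccc4)c3)o2)C(OC)=C(OC)C1=O | intermediate (not isolated)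
11 | 4-{6-[3,4-bis(benzyloxy)phenyl]-5-[(4-methoxybenzyl)oxy]-4-oxo-4H-pyran-2-yl}-2,3,4-trimethoxycyclobut-2-en-1-one (racemic) | COC1(c2cc(=O)c(OCc3ccc(OC)cc3)c(-c3ccc(OCc4ccccc4)c(OCc4ccccc4)c3)o2)C(OC)=C(OC)C1=O | intermediate
12 | (3Z)-4-{6-[3,4-bis(benzyloxy)phenyl]-5-[(4-methoxybenzyl)oxy]-4-oxo-4H-pyran-2-yl}-2,3,4-trimethoxybuta-1,3-dien-1-one | O=C=C(OC)/C(OC)=C(OC)\c1cc(=O)c(OCc2ccc(OC)cc2)c(-c2ccc(OCc3ccccc3)c(OCc3ccccc3)c2)o1 | intermediate (not isolated)
13 | 2-[3,4-bis(benzyloxy)phenyl]-6,7,8-trimethoxy-3-[(4-methoxybenzyl)oxy]-4aH-chromene-4,5-dione (racemic) | COC1=C(OC)C(OC)=C2OC(c3ccc(OCc4ccccc4)c(OCc4ccccc4)c3)=C(OCc3ccc(OC)cc3)C(=O)C2C1=O | intermediate (not isolated)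
14 | 2-[3,4-bis(benzyloxy)phenyl]-5-hydroxy-6,7,8-trimethoxy-3-[(4-methoxybenzyl)oxy]-4H-chromen-4-one | COc1c(OC)c(O)c2c(=O)c(OCc3ccc(OC)cc3)c(-c3ccc(OCc4ccccc4)c(OCc4ccccc4)c3)oc2c1OC | intermediate
15 | 3,5,3',4'-tetrahydroxy-6,7,8-trimethoxyflavone | COc1c(OC)c(O)c2c(=O)c(O)c(-c3ccc(O)c(O)c3)oc2c1OC | target

Total step count: 7. Longest linear sequence: 7 steps (1 to 15); 4 and 8 are purchased.

Steps most likely to fail:

Step 5. The magnesium reagent 9 may attack unexchanged iodide 7 or the pyranone carbonyl, and the hindered magnesium alkoxide 10 may be methylated incompletely or lose selectivity against the pyranone carbonyl oxygen. The fallback would set out from 5 and come back at 11 without the iodide. The diorganozinc 6 from the zincation, which is inert towards the pyranone, would be added as such to 8 (THF, −30 °C to rt; the MgCl2 carried by the reagent is known to promote addition of organozincs to reactive carbonyl groups). Aqueous NH4Cl would give 4-{6-[3,4-bis(benzyloxy)phenyl]-5-[(4-methoxybenzyl)oxy]-4-oxo-4H-pyran-2-yl}-4-hydroxy-2,3-dimethoxycyclobut-2-en-1-one F1. The isolated carbinol would be methylated under neutral conditions (MeI, Ag2O, MeCN, rt) to 11.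

Step 6. The dienylketene 12 may be consumed by dimerization or by acylation of the phenol as it forms, or the methyl ether may open only at temperatures at which it decomposes. The fallback would set out from 7 and come back at 14, with ring A born as a hydroquinone.
- Alkoxide 10, made as in step 5, would be capped with Me3SiCl in place of MeOTf to give 4-{6-[3,4-bis(benzyloxy)phenyl]-5-[(4-methoxybenzyl)oxy]-4-oxo-4H-pyran-2-yl}-2,3-dimethoxy-4-[(trimethylsilyl)oxy]cyclobut-2-en-1-one F2, the silyl ether type on which this ring expansion is best documented.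
- Heating (PhMe, 80–110 °C) should give 2-[3,4-bis(benzyloxy)phenyl]-5-hydroxy-6,7-dimethoxy-3-[(4-methoxybenzyl)oxy]-8-[(trimethylsilyl)oxy]-4H-chromen-4-one F3.
- Methanolysis (K2CO3, MeOH, argon) should give 2-[3,4-bis(benzyloxy)phenyl]-5,8-dihydroxy-6,7-dimethoxy-3-[(4-methoxybenzyl)oxy]-4H-chromen-4-one F4.
- MeI (1.05 equiv) with K2CO3 in acetone should methylate only the 8-hydroxyl, since the 5-hydroxyl is held in its hydrogen bond to the C4 carbonyl.

Step 4. The zincation may stall or may stray to C5 or to a benzylic position, and the diorganozinc may iodinate sluggishly. The fallback would set out from 5 and come back at 11, replacing the thermodynamic zincation by a kinetic deprotonation used at once. Slow addition of 5 to lithium 2,2,6,6-tetramethylpiperidide (from the amine and n-BuLi; THF, −78 °C) should give {6-[3,4-bis(benzyloxy)phenyl]-5-[(4-methoxybenzyl)oxy]-4-oxo-4H-pyran-2-yl}lithium F5. Immediate addition of 8 should give lithium 1-{6-[3,4-bis(benzyloxy)phenyl]-5-[(4-methoxybenzyl)oxy]-4-oxo-4H-pyran-2-yl}-2,3-dimethoxy-4-oxocyclobut-2-en-1-olate F6, and MeOTf should convert it into 11.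

**Further compounds**

F1 | step 5 | 4-{6-[3,4-bis(benzyloxy)phenyl]-5-[(4-methoxybenzyl)oxy]-4-oxo-4H-pyran-2-yl}-4-hydroxy-2,3-dimethoxycyclobut-2-en-1-one (racemic) | OC1(c2cc(=O)c(OCc3ccc(OC)cc3)c(-c3ccc(OCc4ccccc4)c(OCc4ccccc4)c3)o2)C(OC)=C(OC)C1=O
F2 | step 6 | 4-{6-[3,4-bis(benzyloxy)phenyl]-5-[(4-methoxybenzyl)oxy]-4-oxo-4H-pyran-2-yl}-2,3-dimethoxy-4-[(trimethylsilyl)oxy]cyclobut-2-en-1-one (racemic) | C[Si](C)(C)OC1(c2cc(=O)c(OCc3ccc(OC)cc3)c(-c3ccc(OCc4ccccc4)c(OCc4ccccc4)c3)o2)C(OC)=C(OC)C1=O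
F3 | step 6 | 2-[3,4-bis(benzyloxy)phenyl]-5-hydroxy-6,7-dimethoxy-3-[(4-methoxybenzyl)oxy]-8-[(trimethylsilyl)oxy]-4H-chromen-4-one | COc1c(OC)c(O)c2c(=O)c(OCc3ccc(OC)cc3)c(-c3ccc(OCc4ccccc4)c(OCc4ccccc4)c3)oc2c1O[Si](C)(C)C
F4 | step 6 | 2-[3,4-bis(benzyloxy)phenyl]-5,8-dihydroxy-6,7-dimethoxy-3-[(4-methoxybenzyl)oxy]-4H-chromen-4-one | COc1c(OC)c(O)c2c(=O)c(OCc3ccc(OC)cc3)c(-c3ccc(OCc4ccccc4)c(OCc4ccccc4)c3)oc2c1O
F5 | step 4 | {6-[3,4-bis(benzyloxy)phenyl]-5-[(4-methoxybenzyl)oxy]-4-oxo-4H-pyran-2-yl}lithium | [Li]c1cc(=O)c(OCc2ccc(OC)cc2)c(-c2ccc(OCc3ccccc3)c(OCc3ccccc3)c2)o1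
F6 | step 4 | lithium 1-{6-[3,4-bis(benzyloxy)phenyl]-5-[(4-methoxybenzyl)oxy]-4-oxo-4H-pyran-2-yl}-2,3-dimethoxy-4-oxocyclobut-2-en-1-olate (racemic) | [Li]OC1(c2cc(=O)c(OCc3ccc(OC)cc3)c(-c3ccc(OCc4ccccc4)c(OCc4ccccc4)c3)o2)C(OC)=C(OC)C1=O
A1 | direct plan | methyl 8-(benzyloxy)-2,4-dimethoxy-3,5,7-trioxooctanoate | COC(=O)C(OC)C(=O)C(OC)C(=O)CC(=O)COCc1ccccc1
A2 | direct plan | 2-(benzyloxy)-1-(2,4,6-trihydroxy-3,5-dimethoxyphenyl)ethan-1-one | O=C(COCc1ccccc1)c1c(O)c(OC)c(O)c(OC)c1O
A3 | direct plan | 3-(benzyloxy)-2-[3,4-bis(benzyloxy)phenyl]-5,7-dihydroxy-6,8-dimethoxy-4H-chromen-4-one | COc1c(O)c(OC)c2oc(-c3ccc(OCc4ccccc4)c(OCc4ccccc4)c3)c(OCc3ccccc3)c(=O)c2c1O
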